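## Structural features

The target is an aryltetralin cyclolignan. Aromatic ring A (C4a, C5 to C8, C8a; methoxy on C6, free hydroxyl on C7) is fused to the saturated ring B (C1 to C4). C1 carries ring C (4-hydroxy-3,5-dimethoxyphenyl, joined through C1'), C2 and C3 carry the acetoxymethyl arms C9 and C9', and C4 is a methylene group. C1, C2 and C3 are contiguous stereocentres of configuration (1S,2R,3R); the three substituents alternate faces, so all are equatorial on the half-chair and this is the most stable diastereomer. The fragile groups are the two primary acetates (lost to hydride, alkoxide and organometallic reagents, so they must come late), the two electron-rich phenols (oxidation, competing acylation) and the doubly benzylic C1–H. The real difficulty is absolute control of three adjacent centres, of which the diarylmethine C1 cannot be epimerised once formed. The key step exploits the fact that C1 is benzylic to both rings and conjugated with two para oxygens (the C6 methoxy group through C8a, the C4' oxygen through C1'), so it can carry a positive charge. Its neighbour C2 bears C9, which at the aldehyde oxidation level turns C2 into the nucleophilic carbon of an enamine. One auxiliary-controlled centre (C3) can therefore dictate C1 and C2 when the C1–C2 bond closes ring B through a chair.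

## Logic of the disconnections

23 to 22: the two phenolic O–H bonds are traced back to O–benzyl bonds. Free phenols would be acylated along with the primary alcohols and would quench organometallic reagents. The gain is that all earlier chemistry runs on neutral, non-oxidisable aryl ethers. The demand is a final deprotection that is neutral enough to leave two acetates and the C1–H bond alone.

22 to 21: the two acyl C–O bonds are cut. Acetates cannot pass through hydride, fluoride or organolithium steps, so they are installed last but one. The gain is a diol in which both arms are treated alike. The demand is only exhaustive acylation of two primary alcohols at a stage where no phenol is free.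

21 to 20 to 19: the Si–O bond at C9' is cut and C9 is taken from alcohol back to aldehyde. The two arms must differ during ring closure: C9 has to be an aldehyde to form an enamine, and C9' has to be inert. The gain is that 19 is exactly what the ring closure delivers. The demand is a reduction that does not disturb C2 and a desilylation that spares the benzyl ethers.

19 to 18: the C1–C2 bond is cut, opening ring B. This is the strategic cut: it removes two stereocentres and one ring at once and leaves C3 as the only controlled centre. The forward step must ionise C1, make C2 nucleophilic and keep the C9' oxygen masked, all in one flask, and must pass through a chair that places all three substituents equatorial.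

18 to 16: the C9 carbonyl is traced back to a terminal alkene carrying one extra carbon. An aldehyde cannot coexist with an aryllithium, whereas an alkene can. The gain is a robust mask through the organometallic step. The demand is an oxidative cleavage that tolerates an acid-sensitive benzhydrol and electron-rich arenes.

16 to 12 and 14: the C1–C8a bond is cut. This joins the ring A chain piece to ring C convergently, and the carbinol configuration is irrelevant because it is erased on ionisation. The demand is halogen–metal exchange at C8a in the presence of a silyl ether and an alkene, and a non-enolisable aldehyde partner.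

12 to 11 to 10: the Si–O bond is cut, and the C9' alcohol is traced back to the imide carbonyl bearing the auxiliary. The gain is that the stereocentre sits alpha to a carbonyl group, where it can be made by enolate chemistry. The demand is removal of the auxiliary without epimerisation and without touching the aryl bromide.

10 to 8 and 4: the C3–C4 bond is cut. This places the only externally controlled stereocentre at an enolate carbon and gives two simple pieces. The demand is high facial selectivity and the correct auxiliary enantiomer: the (R)-oxazolidinone, because the incoming arylmethyl group outranks the resident allyl chain.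

8 to 5 and 6; 4 to 3 to 2 to 1; 14 to 13: these are functional-group changes only (N-acylation; O-benzylation, reduction and bromination; O-benzylation). They lead to three purchasable building blocks and the auxiliary. The regiochemistry of ring A (C8a para to the methoxy group, C4a para to the protected hydroxyl) is already fixed in 1.

## Other disconnections considered

Alternative 1: The cut runs through ring A itself. C4a–C8a and C7–C8 are disconnected, which turns ring A into a 4-methoxyfuran-2-yl group on C4 and turns C8a/C8 into the alkyne of an ethynyl ketone at C1. This gives the open-chain furyl ynone A1.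
- Forward step: heating A1 in toluene should bring about an intramolecular Diels–Alder reaction between the furan (its 2- and 5-positions are C4a and C7) and the ynone. The oxygen-bridged adduct would open at the C4a–O bond, where the cation is stabilised by the C6 methoxy group, and aromatise to the tetralone A2 with the C7 hydroxyl already free.
- In favour: ring A and ring B are built in one reagent-free thermal step. The OMe/OH pattern is written into the furan, ring A needs no protecting group, and C2 next to the ketone can settle into the trans arrangement.
- Against: the step sets no stereocentre and leaves ring C and C1 untouched. Ring C would have to be added as an aryl-metal to the C1 ketone of A2 in the presence of two acetates, a free phenol and a beta-acetoxy ketone that can eliminate acetic acid. The resulting tertiary benzylic alcohol would then have to be reduced with hydride entering cis to C9, against the normal preference for attack anti to the C2 substituent, so the 1,2-cis isomer is the likely outcome. The syn C2/C3 pair must also be set in the open chain of A1, and alkoxyfurans and terminal ynones are both sensitive.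
- Comparison: on structure the alternative is the better in rings formed per step (two against one) and in protecting groups on ring A. On mechanism, a pericyclic step with no ionic intermediate is at least the equal of the cationic closure of step 11 in reliability. It is weaker where the target is hardest, at C1, which step 11 sets together with C2 under the control of C3. On step economy no saving is expected: A1 should cost about as many steps as 18, and three or more operations follow A2.

Alternative 2: The two bonds C2–C9 and C3–C9' are cut. This removes both one-carbon arms and leaves the 1-aryl-1,4-dihydronaphthalene A3, whose C2=C3 double bond takes up two molecules of CO.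
- Forward step: Pd(OCOCF3)2 with a diimine ligand, CO, methanol and benzoquinone should add two methoxycarbonyl groups syn across the alkene (alkoxycarbonyl-palladium addition, CO insertion, methanolysis, with benzoquinone returning the metal to divalent palladium). NaOMe in the same pot would then equilibrate the cis diester to the all-equatorial diester A4.
- In favour: two C–C bonds form at once, both arms at the same oxidation level. LiAlH4 would take A4 straight to diol 21, so no silyl ether and no differentiation of C9 from C9' is needed. The end game is one step shorter than from 19, and on this point the alternative is the better. The face on which the palladium adds does not matter, since either cis diester converges on A4. This thermodynamic control of C2 and C3 is the equal of the C2 equilibration in the chosen plan.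
- Against: everything rests on enantiopure A3, whose only stereocentre C1 is diaryl-substituted and allylic. Migration of the double bond into conjugation, or dehydrogenation to the naphthalene by benzoquinone or by a palladium hydride, would erase it. Internal cyclic alkenes also carbonylate less readily than terminal ones, and pressurised CO is a toxic gas that the chosen plan avoids. Making A3 as a single enantiomer is a separate problem of about the size of making 18.
- Comparison: on structure it forms more C–C bonds in the step but no ring and no stereocentre from scratch. On mechanism it relies on equilibration only, which is safe for C2 and C3 but gives no handle on C1. On step economy it is better after the key step and probably no better before it.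

Alternative 3: The bonds C2–C9 and C1–C8a are cut. C9 is supplied by an orthoformate, and the precursor is the E-configured homoallylic alcohol A5, which carries only the C3 stereocentre, a styrene (C1=C2 with ring C) and an unbrominated ring A.
- Forward step: Me3SiOTf should ionise the mixed orthoformate formed in the flask from A5 and HC(OMe)3. The styrene carbon C2 attacks the dialkoxycarbenium carbon (Prins step, closing the five-membered acetal ring), and ring A captures the C1 benzylic cation para to its methoxy group (Friedel–Crafts step, closing ring B) to give the tricyclic acetal A6.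
- In favour: two C–C bonds, two rings and two stereocentres arise in one operation. On bonds and rings per step the alternative is the better, and on stereocentres set it is the equal of step 11. No aryl bromide, organolithium or silyl ether is needed, so A5 should be reachable in fewer steps than 18; on step economy before the key step it is the better. The end game from A6 (acetal hydrolysis, reduction to 21, acetylation, hydrogenolysis) is as long as that from 19.
- Against: the C2/C3 relation is decided when the five-membered acetal ring closes. That closure lacks the clear equatorial bias of a six-membered chair, and it must come out trans-fused although cis-fused bicyclic acetals are normally less strained. A wrong C2 cannot be repaired while C9 is locked as an acetal. The C1 cation may also be captured by methanol released from the orthoformate, and Me3SiOTf is a harsher medium for two benzyl ethers than one equivalent of trifluoroacetic acid.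
- Comparison: both plans pass through the same kind of C1 benzylic cation and differ in which bond closes ring B (C1–C8a here, C1–C2 in step 11). The chosen plan is preferred because its stereo-determining closure is a six-membered chair with a correctable C2, at the price of a longer way to the precursor.

Key step: step 11

Remark on the chemistry: tetralin numbering (C1 to C4 in ring B, C9 on C2, C9' on C3) is used for all intermediates. The C9' oxygen is carried as a tert-butyldiphenylsilyl ether, not a tert-butyldimethylsilyl ether, because a silyl group lost under trifluoroacetic acid would free a gamma-hydroxy aldehyde that closes to a lactol and a hydroxyl that traps the C1 cation.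

Step 1
Reactants: 1 6-bromovanillin (2-bromo-4-hydroxy-5-methoxybenzaldehyde)
Product: 2 4-(benzyloxy)-2-bromo-5-methoxybenzaldehyde
Conditions: BnBr, K2CO3, DMF, 25 °C
Reagents that add atoms: benzyl bromide, BrCc1ccccc1
Why: Williamson ether synthesis: the phenol, acidified by the para formyl group, is deprotonated by K2CO3 and the phenoxide displaces bromide from benzyl bromide (SN2); the aldehyde and the aryl bromide do not react.

Step 2
Reactants: 2 4-(benzyloxy)-2-bromo-5-methoxybenzaldehyde
Product: 3 [4-(benzyloxy)-2-bromo-5-methoxyphenyl]methanol
Conditions: NaBH4, MeOH/THF, 0 °C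
Reagents that add atoms: none
Why: Borohydride reduction of an aromatic aldehyde to the benzylic alcohol; the aryl bromide and the benzyl ether are inert to NaBH4.

Step 3
Reactants: 3 [4-(benzyloxy)-2-bromo-5-methoxyphenyl]methanol
Product: 4 4-(benzyloxy)-2-bromo-5-methoxybenzyl bromide
Conditions: PBr3, CH2Cl2, 0 °C
Reagents that add atoms: phosphorus tribromide, BrP(Br)Br
Why: The alcohol is converted into a bromophosphite ester that bromide displaces (SN2) at the activated benzylic carbon; low temperature and a neutral work-up keep the electron-rich benzylic bromide from self-alkylation, and it is used soon after preparation.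

Step 4
Reactants: 5 4-pentenoic acid; 6 (4R)-4-benzyl-1,3-oxazolidin-2-one
Product: 8 (4R)-4-benzyl-3-(pent-4-enoyl)-1,3-oxazolidin-2-one, via mixed pivalic anhydride 7 (not isolated)
Conditions: t-BuCOCl, Et3N, THF, −20 °C; then LiCl, 6, −20 → 25 °C
Reagents that add atoms: none
Why: N-Acylation by the mixed anhydride method: the carboxylate attacks pivaloyl chloride, and the oxazolidinone, activated by LiCl and Et3N, is acylated at the unhindered pentenoyl carbonyl and not at the pivaloyl one; the auxiliary stereocentre is untouched.

Step 5
Reactants: 8 (4R)-4-benzyl-3-(pent-4-enoyl)-1,3-oxazolidin-2-one; 4 4-(benzyloxy)-2-bromo-5-methoxybenzyl bromide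
Product: 10 (4R)-4-benzyl-3-[(2S)-2-{[4-(benzyloxy)-2-bromo-5-methoxyphenyl]methyl}pent-4-enoyl]-1,3-oxazolidin-2-one, via sodium Z-enolate 9 (not isolated)
Conditions: NaN(SiMe3)2, THF, −78 °C; then 4, −78 → −45 °C
Reagents that add atoms: none
Why: Evans asymmetric alkylation: the chelated Z-enolate 9 is blocked on the face syn to the C4 benzyl group of the auxiliary, so the reactive benzylic bromide enters from the other face and the new stereocentre (the later C3) should form as (2S); the (R)-auxiliary is the one that gives this sense, because the incoming arylmethyl group outranks the resident allyl chain.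

Step 6
Reactants: 10 (4R)-4-benzyl-3-[(2S)-2-{[4-(benzyloxy)-2-bromo-5-methoxyphenyl]methyl}pent-4-enoyl]-1,3-oxazolidin-2-one
Product: 11 (2S)-2-{[4-(benzyloxy)-2-bromo-5-methoxyphenyl]methyl}pent-4-en-1-ol
Conditions: LiBH4, MeOH (1 equiv), THF, 0 °C
Reagents that add atoms: none
Why: Reductive removal of the auxiliary: lithium-activated hydride attack at the exocyclic imide carbonyl and reduction of the resulting aldehyde give the primary alcohol and return the oxazolidinone; the alpha stereocentre is not deprotonated, and the aryl bromide, alkene and benzyl ether are inert to LiBH4.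

Step 7
Reactants: 11 (2S)-2-{[4-(benzyloxy)-2-bromo-5-methoxyphenyl]methyl}pent-4-en-1-ol
Product: 12 tert-butyl{[(2S)-2-{[4-(benzyloxy)-2-bromo-5-methoxyphenyl]methyl}pent-4-en-1-yl]oxy}diphenylsilane
Conditions: t-BuPh2SiCl, imidazole, CH2Cl2, 25 °C
Reagents that add atoms: tert-butyl(chloro)diphenylsilane, CC(C)(C)[Si](Cl)(c1ccccc1)c1ccccc1
Why: Imidazole-assisted silylation of a primary alcohol; the tert-butyldiphenylsilyl ether is chosen because it withstands n-BuLi at low temperature and the trifluoroacetic acid of step 11.

Step 8
Reactants: 13 syringaldehyde (4-hydroxy-3,5-dimethoxybenzaldehyde)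
Product: 14 4-(benzyloxy)-3,5-dimethoxybenzaldehyde
Conditions: BnBr, K2CO3, DMF, 60 °C
Reagents that add atoms: benzyl bromide, BrCc1ccccc1
Why: Williamson ether synthesis on an acidic phenol flanked by two methoxy groups; mild heating makes up for the steric shielding.

Step 9
Reactants: 12 tert-butyl{[(2S)-2-{[4-(benzyloxy)-2-bromo-5-methoxyphenyl]methyl}pent-4-en-1-yl]oxy}diphenylsilane; 14 4-(benzyloxy)-3,5-dimethoxybenzaldehyde
Product: 16 [5-(benzyloxy)-4-methoxy-2-{(2S)-2-[(tert-butyldiphenylsilyloxy)methyl]pent-4-en-1-yl}phenyl][4-(benzyloxy)-3,5-dimethoxyphenyl]methanol (both carbinol epimers), via aryllithium 15 (not isolated)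
Conditions: n-BuLi, THF, −78 °C; then 14, −78 → −30 °C; aq NH4Cl
Reagents that add atoms: none
Why: Bromine–lithium exchange at C8a is fast at −78 °C and outruns deprotonation or attack on the silyl ether, and the aryllithium adds 1,2 to the non-enolisable aldehyde to form the C1–C8a bond; the carbinol centre forms without control, which does not matter because it becomes planar in step 11.

Step 10
Reactants: 16 [5-(benzyloxy)-4-methoxy-2-{(2S)-2-[(tert-butyldiphenylsilyloxy)methyl]pent-4-en-1-yl}phenyl][4-(benzyloxy)-3,5-dimethoxyphenyl]methanol
Product: 18 (3R)-4-{4-(benzyloxy)-2-[(4-benzyloxy-3,5-dimethoxyphenyl)(hydroxy)methyl]-5-methoxyphenyl}-3-[(tert-butyldiphenylsilyloxy)methyl]butanal (both carbinol epimers), via terminal 1,2-diol 17 (not isolated)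
Conditions: K2OsO4·2H2O (2 mol%), NaIO4, 2,6-lutidine, dioxane/H2O, 25 °C
Reagents that add atoms: sodium periodate, [Na+].[O-]I(=O)(=O)=O (source of the carbonyl oxygen, passed on through the osmium oxo catalyst)
Why: Lemieux–Johnson oxidation: OsO4 formed from the osmate by periodate dihydroxylates the only alkene and periodate cleaves diol 17 to the aldehyde with loss of formaldehyde; 2,6-lutidine buffers the iodic acid, which protects the acid-labile benzhydrol and suppresses over-oxidation, and the non-volatile osmate salt avoids handling OsO4 itself.

Step 11
Reactants: 18 (3R)-4-{4-(benzyloxy)-2-[(4-benzyloxy-3,5-dimethoxyphenyl)(hydroxy)methyl]-5-methoxyphenyl}-3-[(tert-butyldiphenylsilyloxy)methyl]butanal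
Product: 19 (1S,2R,3R)-7-(benzyloxy)-1-[4-(benzyloxy)-3,5-dimethoxyphenyl]-3-[(tert-butyldiphenylsilyloxy)methyl]-6-methoxy-1,2,3,4-tetrahydronaphthalene-2-carbaldehyde
Conditions: (5R)-5-benzyl-2,2,3-trimethylimidazolidin-4-one·CF3CO2H (20 mol%), CF3CO2H (1 equiv), CH2Cl2 (0.02 M), −20 → 20 °C
Reagents that add atoms: none
Why: Trifluoroacetic acid protonates the carbinol and water leaves, giving the C1 benzhydryl cation, which is stabilised through C8a by the C6 methoxy group of ring A and by the para oxygen of ring C; in the same flask the imidazolidinone condenses with the aldehyde to the E-enamine, whose carbon C2 adds to C1, and hydrolysis of the iminium ion releases 19 and the amine. The closest known reaction type is the enamine-catalysed SN1-type alpha-alkylation of aldehydes with diarylmethanols, run here intramolecularly. Ring B closes in the 6-(enolexo)-exo-trig mode, with the enamine double bond C2=C9 outside the new ring and the cation attacked along its empty p orbital. C2 is controlled by the C3 stereocentre: in the chair-like transition state the silyloxymethyl arm on C3 and the enamine unit on C2 both sit equatorial and hence trans; the (5R) catalyst is expected to be the matched enantiomer, since with the enamine turned away from the gem-dimethyl carbon its benzyl group covers the opposite face of C2, and C2 can also equilibrate to the trans aldehyde through the enamine after closure. C1 is controlled by the same chair: ring C takes the equatorial position, away from the axial hydrogen on C3 and anti to the enamine, so C1 and C2 should become trans. The step needs C-alkylation to win over reversible capture of the cation by water or by a second molecule, which the six-membered intramolecular closure and high dilution secure; it also needs the C9' oxygen to stay masked, which the acid-stable tert-butyldiphenylsilyl ether secures, and the single alpha carbon of the aldehyde leaves no regiochemical choice.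

Step 12
Reactants: 19 (1S,2R,3R)-7-(benzyloxy)-1-[4-(benzyloxy)-3,5-dimethoxyphenyl]-3-[(tert-butyldiphenylsilyloxy)methyl]-6-methoxy-1,2,3,4-tetrahydronaphthalene-2-carbaldehyde
Product: 20 {(1S,2R,3R)-7-(benzyloxy)-1-[4-(benzyloxy)-3,5-dimethoxyphenyl]-3-[(tert-butyldiphenylsilyloxy)methyl]-6-methoxy-1,2,3,4-tetrahydronaphthalen-2-yl}methanol
Conditions: NaBH4, MeOH/THF, 0 °C
Reagents that add atoms: none
Why: Borohydride reduction of the aldehyde to the C9 primary alcohol; it is run soon after step 11, and C2 is already in its most stable trans arrangement, so mild base cannot move it to a worse one.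

Step 13
Reactants: 20 {(1S,2R,3R)-7-(benzyloxy)-1-[4-(benzyloxy)-3,5-dimethoxyphenyl]-3-[(tert-butyldiphenylsilyloxy)methyl]-6-methoxy-1,2,3,4-tetrahydronaphthalen-2-yl}methanol
Product: 21 {(1S,2R,3R)-7-(benzyloxy)-1-[4-(benzyloxy)-3,5-dimethoxyphenyl]-6-methoxy-1,2,3,4-tetrahydronaphthalene-2,3-diyl}dimethanol
Conditions: Bu4NF, THF, 25 °C
Reagents that add atoms: none
Why: Fluoride-induced cleavage of the silyl ether, driven by the strong Si–F bond; benzyl ethers and the three stereocentres are inert, and silyl migration between the two primary oxygens is immaterial because both end up free.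

Step 14
Reactants: 21 {(1S,2R,3R)-7-(benzyloxy)-1-[4-(benzyloxy)-3,5-dimethoxyphenyl]-6-methoxy-1,2,3,4-tetrahydronaphthalene-2,3-diyl}dimethanol
Product: 22 {(1S,2R,3R)-7-(benzyloxy)-1-[4-(benzyloxy)-3,5-dimethoxyphenyl]-6-methoxy-1,2,3,4-tetrahydronaphthalene-2,3-diyl}bis(methylene) diacetate
Conditions: Ac2O, pyridine, DMAP (cat.), CH2Cl2, 25 °C
Reagents that add atoms: acetic anhydride, CC(=O)OC(C)=O
Why: DMAP-catalysed acylation converts both primary alcohols into acetates; no phenol is free at this stage, so there is no selectivity problem.

Step 15
Reactants: 22 {(1S,2R,3R)-7-(benzyloxy)-1-[4-(benzyloxy)-3,5-dimethoxyphenyl]-6-methoxy-1,2,3,4-tetrahydronaphthalene-2,3-diyl}bis(methylene) diacetate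
Product: 23 {(1S,2R,3R)-7-hydroxy-1-(4-hydroxy-3,5-dimethoxyphenyl)-6-methoxy-1,2,3,4-tetrahydronaphthalene-2,3-diyl}bis(methylene) diacetate (CNP0265800.1)
Conditions: H2 (1 atm), 10% Pd/C, EtOAc, 25 °C
Reagents that add atoms: none
Why: Catalytic hydrogenolysis cleaves the two aryl benzyl ethers at the benzylic C–O bonds under neutral conditions; acetates, aryl methyl ethers and the C1–H diarylmethine bond (no heteroatom leaving group) are not cleaved, so the target should result without further manipulation.

Compound list

1 | 6-bromovanillin (2-bromo-4-hydroxy-5-methoxybenzaldehyde) | COc1cc(C=O)c(Br)cc1O | starting material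
2 | 4-(benzyloxy)-2-bromo-5-methoxybenzaldehyde | COc1cc(C=O)c(Br)cc1OCc1ccccc1 | intermediate
3 | [4-(benzyloxy)-2-bromo-5-methoxyphenyl]methanol | COc1cc(CO)c(Br)cc1OCc1ccccc1 | intermediate
4 | 4-(benzyloxy)-2-bromo-5-methoxybenzyl bromide | COc1cc(CBr)c(Br)cc1OCc1ccccc1 | intermediate
5 | 4-pentenoic acid | C=CCCC(=O)O | starting material
6 | (4R)-4-benzyl-1,3-oxazolidin-2-one | O=C1OC[C@@H](Cc2ccccc2)N1 | starting material
7 | pent-4-enoic pivalic anhydride (not isolated) | C=CCCC(=O)OC(=O)C(C)(C)C | intermediate
8 | (4R)-4-benzyl-3-(pent-4-enoyl)-1,3-oxazolidin-2-one | C=CCCC(=O)N1[C@H](Cc2ccccc2)COC1=O | intermediate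
9 | sodium (Z)-enolate of 8 (not isolated) | C=CC/C=C(\[O-])N1[C@H](Cc2ccccc2)COC1=O.[Na+] | intermediate
10 | (4R)-4-benzyl-3-[(2S)-2-{[4-(benzyloxy)-2-bromo-5-methoxyphenyl]methyl}pent-4-enoyl]-1,3-oxazolidin-2-one | C=CC[C@@H](Cc1cc(OC)c(OCc2ccccc2)cc1Br)C(=O)N1[C@H](Cc2ccccc2)COC1=O | intermediate
11 | (2S)-2-{[4-(benzyloxy)-2-bromo-5-methoxyphenyl]methyl}pent-4-en-1-ol | C=CC[C@@H](Cc1cc(OC)c(OCc2ccccc2)cc1Br)CO | intermediate
12 | tert-butyl{[(2S)-2-{[4-(benzyloxy)-2-bromo-5-methoxyphenyl]methyl}pent-4-en-1-yl]oxy}diphenylsilane | C=CC[C@@H](Cc1cc(OC)c(OCc2ccccc2)cc1Br)CO[Si](c1ccccc1)(c1ccccc1)C(C)(C)C | intermediate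
13 | syringaldehyde (4-hydroxy-3,5-dimethoxybenzaldehyde) | COc1cc(C=O)cc(OC)c1O | starting material
14 | 4-(benzyloxy)-3,5-dimethoxybenzaldehyde | COc1cc(C=O)cc(OC)c1OCc1ccccc1 | intermediate
15 | [5-(benzyloxy)-4-methoxy-2-{(2S)-2-[(tert-butyldiphenylsilyloxy)methyl]pent-4-en-1-yl}phenyl]lithium (not isolated) | C=CC[C@@H](Cc1cc(OC)c(OCc2ccccc2)cc1[Li])CO[Si](c1ccccc1)(c1ccccc1)C(C)(C)C | intermediate
16 | [5-(benzyloxy)-4-methoxy-2-{(2S)-2-[(tert-butyldiphenylsilyloxy)methyl]pent-4-en-1-yl}phenyl][4-(benzyloxy)-3,5-dimethoxyphenyl]methanol, both carbinol epimers | C=CC[C@@H](Cc1cc(OC)c(OCc2ccccc2)cc1C(O)c1cc(OC)c(OCc2ccccc2)c(OC)c1)CO[Si](c1ccccc1)(c1ccccc1)C(C)(C)C | intermediate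
17 | (4R)-5-{4-(benzyloxy)-2-[(4-benzyloxy-3,5-dimethoxyphenyl)(hydroxy)methyl]-5-methoxyphenyl}-4-[(tert-butyldiphenylsilyloxy)methyl]pentane-1,2-diol, mixture at C2 and at the carbinol carbon (not isolated) | OCC(O)C[C@@H](Cc1cc(OC)c(OCc2ccccc2)cc1C(O)c1cc(OC)c(OCc2ccccc2)c(OC)c1)CO[Si](c1ccccc1)(c1ccccc1)C(C)(C)C | intermediate
18 | (3R)-4-{4-(benzyloxy)-2-[(4-benzyloxy-3,5-dimethoxyphenyl)(hydroxy)methyl]-5-methoxyphenyl}-3-[(tert-butyldiphenylsilyloxy)methyl]butanal, both carbinol epimers | COc1cc(C[C@@H](CO[Si](c2ccccc2)(c2ccccc2)C(C)(C)C)CC=O)c(cc1OCc1ccccc1)C(O)c1cc(OC)c(OCc2ccccc2)c(OC)c1 | intermediate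
19 | (1S,2R,3R)-7-(benzyloxy)-1-[4-(benzyloxy)-3,5-dimethoxyphenyl]-3-[(tert-butyldiphenylsilyloxy)methyl]-6-methoxy-1,2,3,4-tetrahydronaphthalene-2-carbaldehyde | COc1cc2c(cc1OCc1ccccc1)[C@H](c1cc(OC)c(OCc3ccccc3)c(OC)c1)[C@@H](C=O)[C@H](CO[Si](c1ccccc1)(c1ccccc1)C(C)(C)C)C2 | intermediate
20 | {(1S,2R,3R)-7-(benzyloxy)-1-[4-(benzyloxy)-3,5-dimethoxyphenyl]-3-[(tert-butyldiphenylsilyloxy)methyl]-6-methoxy-1,2,3,4-tetrahydronaphthalen-2-yl}methanol | COc1cc2c(cc1OCc1ccccc1)[C@H](c1cc(OC)c(OCc3ccccc3)c(OC)c1)[C@@H](CO)[C@H](CO[Si](c1ccccc1)(c1ccccc1)C(C)(C)C)C2 | intermediate
21 | {(1S,2R,3R)-7-(benzyloxy)-1-[4-(benzyloxy)-3,5-dimethoxyphenyl]-6-methoxy-1,2,3,4-tetrahydronaphthalene-2,3-diyl}dimethanol | COc1cc2c(cc1OCc1ccccc1)[C@H](c1cc(OC)c(OCc3ccccc3)c(OC)c1)[C@@H](CO)[C@H](CO)C2 | intermediate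
22 | {(1S,2R,3R)-7-(benzyloxy)-1-[4-(benzyloxy)-3,5-dimethoxyphenyl]-6-methoxy-1,2,3,4-tetrahydronaphthalene-2,3-diyl}bis(methylene) diacetate | COc1cc2c(cc1OCc1ccccc1)[C@H](c1cc(OC)c(OCc3ccccc3)c(OC)c1)[C@@H](COC(C)=O)[C@H](COC(C)=O)C2 | intermediate
23 | {(1S,2R,3R)-7-hydroxy-1-(4-hydroxy-3,5-dimethoxyphenyl)-6-methoxy-1,2,3,4-tetrahydronaphthalene-2,3-diyl}bis(methylene) diacetate | COc1cc2c(cc1O)[C@H](c1cc(OC)c(O)c(OC)c1)[C@@H](COC(C)=O)[C@H](COC(C)=O)C2 | target

Total step count: 15. Longest linear sequence: 13 steps (from 1 through steps 1 to 3, 5 to 7 and 9 to 15 to 23); steps 4 and 8 are side branches.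

Steps least certain to work

Step 11 (key step). The most likely failure is capture of the C1 cation by oxygen nucleophiles, or by the electron-rich ring C of a second molecule, faster than by the enamine. The acid needed for ionisation keeps most of the amine protonated, so the standing concentration of enamine is low. A second risk is incomplete facial control at C1, which cannot be corrected later. Fallback, from 18 back to 19: the nucleophile is made stoichiometrically beforehand instead of catalytically. Treatment of 18 with t-BuMe2SiOTf and Et3N in CH2Cl2 should convert the aldehyde into its silyl enol ether and silylate the carbinol oxygen, giving the bis(tert-butyldimethylsilyl) enol ether F1. BF3·OEt2 in CH2Cl2 at −78 °C would then ionise the benzhydryl silyl ether, and the enol ether would close ring B in a Mukaiyama-type SN1 alkylation through the same chair. Aqueous work-up and, if needed, brief exposure to DBU to settle C2 would return 19.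

Step 10. The most likely failure is acid-promoted ionisation of the electron-rich benzhydrol by iodic acid formed during the cleavage, with over-oxidation of the diol to a hydroxy ketone and self-condensation of the hydroxy aldehyde during purification as further losses. Fallback, from 12 back to 18: the alkene is cleaved before the carbinol exists. The same osmate/periodate cleavage applied to 12 gives the bromo aldehyde F2. HC(OMe)3 and pyridinium p-toluenesulfonate in MeOH convert it into the dimethyl acetal F3, which survives organolithium reagents. Bromine–lithium exchange and addition to 14 as in step 9 give the carbinol acetal F4, and pyridinium p-toluenesulfonate in wet acetone releases the aldehyde to rejoin the route at 18.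

Step 9. The most likely failure is consumption of the aryllithium before the aldehyde is added, by proton transfer or by alkylation with the 1-bromobutane formed in the exchange, together with incomplete exchange on the electron-rich ring. Fallback, from 12 back to 16: no organolithium is used. Miyaura borylation (bis(pinacolato)diboron, PdCl2(dppf), KOAc, dioxane, 80 °C) gives the aryl pinacol boronate F5. Rhodium-catalysed 1,2-addition of F5 to 14 ([Rh(OH)(cod)]2, K3PO4, dioxane/H2O, 60 °C) then forms the C1–C8a bond and returns 16.

Further compounds

F1 | step 11 | tert-butyldimethylsilyl enol ether of 18 (E/Z mixture) with a tert-butyldimethylsilyl ether on the carbinol oxygen | CC(C)(C)[Si](C)(C)OC=C[C@@H](Cc1cc(OC)c(OCc2ccccc2)cc1C(O[Si](C)(C)C(C)(C)C)c1cc(OC)c(OCc2ccccc2)c(OC)c1)CO[Si](c1ccccc1)(c1ccccc1)C(C)(C)C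
F2 | step 10 | (3R)-4-[4-(benzyloxy)-2-bromo-5-methoxyphenyl]-3-[(tert-butyldiphenylsilyloxy)methyl]butanal | O=CC[C@@H](Cc1cc(OC)c(OCc2ccccc2)cc1Br)CO[Si](c1ccccc1)(c1ccccc1)C(C)(C)C
F3 | step 10 | dimethyl acetal of F2 | COC(OC)C[C@@H](Cc1cc(OC)c(OCc2ccccc2)cc1Br)CO[Si](c1ccccc1)(c1ccccc1)C(C)(C)C
F4 | step 10 | dimethyl acetal of 18 (both carbinol epimers) | COC(OC)C[C@@H](Cc1cc(OC)c(OCc2ccccc2)cc1C(O)c1cc(OC)c(OCc2ccccc2)c(OC)c1)CO[Si](c1ccccc1)(c1ccccc1)C(C)(C)C
F5 | step 9 | aryl pinacol boronate from 12 (Bpin in place of Br) | C=CC[C@@H](Cc1cc(OC)c(OCc2ccccc2)cc1B1OC(C)(C)C(C)(C)O1)CO[Si](c1ccccc1)(c1ccccc1)C(C)(C)C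
A1 | alternative 1 | 4,5-syn-4,5-bis(acetoxymethyl)-6-(4-methoxyfuran-2-yl)hex-1-yn-3-one, configured as C2 and C3 of the target | COc1coc(C[C@@H](COC(C)=O)[C@H](COC(C)=O)C(=O)C#C)c1
A2 | alternative 1 | 2,3-trans-bis(acetoxymethyl)-7-hydroxy-6-methoxy-1-tetralone | COc1cc2c(cc1O)C(=O)[C@@H](COC(C)=O)[C@H](COC(C)=O)C2
A3 | alternative 2 | (1S)-7-(benzyloxy)-1-[4-(benzyloxy)-3,5-dimethoxyphenyl]-6-methoxy-1,4-dihydronaphthalene | COc1cc2c(cc1OCc1ccccc1)[C@H](c1cc(OC)c(OCc3ccccc3)c(OC)c1)C=CC2
A4 | alternative 2 | all-trans dimethyl 7-(benzyloxy)-1-[4-(benzyloxy)-3,5-dimethoxyphenyl]-6-methoxytetralin-2,3-dicarboxylate | COc1cc2c(cc1OCc1ccccc1)[C@H](c1cc(OC)c(OCc3ccccc3)c(OC)c1)[C@@H](C(=O)OC)[C@H](C(=O)OC)C2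
A5 | alternative 3 | (E)-2-[4-(benzyloxy)-3-methoxybenzyl]-4-[4-(benzyloxy)-3,5-dimethoxyphenyl]but-3-en-1-ol, configured at C2 as C3 of the target | OC[C@H](Cc1ccc(OCc2ccccc2)c(OC)c1)/C=C/c1cc(OC)c(OCc2ccccc2)c(OC)c1
A6 | alternative 3 | all-trans 1-aryltetralin fused across C2–C3 to a 2-methoxytetrahydrofuran (methyl acetal of the C9 lactol) | COc1cc2c(cc1OCc1ccccc1)[C@H](c1cc(OC)c(OCc3ccccc3)c(OC)c1)[C@@H](C(OC)O5)[C@H](C5)C2
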